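The earlier runs and the new flask are simulated from invented constants; the scatter is artificial.

34.1% of the L charged in Saturday's run is missing at its last reading when L and Q are added up, and I start from that number.

| flask | L | remark | time |
|---|---|---|---|
| Sunday's | 0.0058 M | run made earlier |  |
| Saturday's | 0.057 M | run made earlier |  |
| gamma | 0.021 M |  | 2.5 min |
| beta | 0.0050 M |  | 2.5 min |
| delta | 0.015 M |  | 2.5 min |
| alpha | 0.040 M |  | 2.5 min |
| eta | 0.030 M |  | 2.5 min |

| run | time / s | Q / % | L / % |
|---|---|---|---|
| Sunday's | 10.0 | 10.9 | 81.6 |
| Sunday's | 15.0 | 14.2 | 77.9 |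
| Sunday's | 20.0 | 14.5 | 74.3 |
| Sunday's | 30.0 | 19.3 | 70.6 |
| Sunday's | 50.0 | 19.9 | 66.8 |
| Sunday's | 80.0 | 18.1 | 65.0 |
| Saturday's | 10.0 | 10.8 | 77.6 |
| Saturday's | 20.0 | 17.5 | 62.8 |
| Saturday's | 30.0 | 24.1 | 51.4 |
| Saturday's | 40.0 | 29.5 | 45.2 |
| Saturday's | 50.0 | 29.6 | 39.8 |
| Saturday's | 60.0 | 34.5 | 37.5 |
| Saturday's | 80.0 | 32.0 | 33.9 |

(each reading ± 1 percentage point)

* all flasks from highest to lowest amount of Q, in percent of the L charged, at 2.5 min (gamma / beta / delta / alpha / eta)
* the amount of Q, in percent of the L charged of the flask you put first, at 2.5 min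
* the amount of Q, in percent of the L charged of the flask you put last, at 2.5 min

- a reading or a percentage of Q counts all its forms, free or not
- a reading of L is of its free form alone

A reading of Q counts a pair of L and Q once, while the pair holds two L, so the missing share is the pairs, provided nothing else takes L. Pairs over the square of free L, here 52.1 /M, is my pairing strength, an apparent equilibrium constant. Sunday's reading at 50.0 s then leaves free Q at 0.0962 of free L. Under that proviso free L, plus free Q, plus twice the pairs add up to the charge. Solving that gives 33.0% Q for alpha and 18.9% for beta. Pairs grow with the square of free L, so I commit to the order of the charges, with alpha above beta.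

But one reading is thin. Saturday's reading at 60.0 s gives 34.9 /M instead. The free ratio then becomes 0.163, and alpha comes to 32.2%, beta to 20.3%.

Is the asked time, twice the time of Sunday's last reading, still the plateau? Sunday's L falls 1.8 percentage points in the last 30.0 s, against 18 points in the first 10.0 s, so I read it as levelled. Anything else taking L would hide in the gap, though, so I lean low.

The forecast gives alpha > eta > gamma > delta > beta, with 32% (29% to 35%) first and 18% (15% to 21%) last, “so the order follows the charge”. Its order is mine, and its numbers stand a little below mine.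

    L ⇌ Q (K = 0.130, k = 0.0130 /s)
    Q ⇌ D (K = 0.500, k = 0.00360 /s)
    D ⇌ L (k = 0.00240 /s)
    Q → J (k = 0.00480 /s)
    L + Q ⇌ E, settled at all times (K = 390 /M)

The flasks give alpha > eta > gamma > delta > beta, with 31.6% of Q in alpha and 17.9% in beta, E being my pair; my reckoning with 52.1 /M stands 1.4 points high for alpha and 1 point high for beta. At 25.0 min alpha holds 21.1% of Q. With the same 52.1 /M and free ratio, the neighbour of beta charged with 0.013 M of L reckons to 25.4% of Q, and that flask holds 23.9% of Q.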